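## Retrosynthetic overview

1. Target 18 ⇐ desilylation and aldehyde-level reduction of the trans-2-aryl-3-(dimethoxymethyl)-2,3-dihydrobenzofuran 15.
2. 15 ⇐ oxidative ring contraction (1,2-shift of the ring A carbon from C4 to C3) of the (R)-2-aryl-2H-chromene 14; the furan ring is the last ring made, by contraction of the pyran ring.
3. 14 ⇐ catalytic enantioselective opening and 6-endo C–O closure of benzodioxaborin 13 (dioxaborin ring first, then pyran ring); 13 ⇐ phenol 10 + enal 12 + PhB(OH)2.
4. 10 ⇐ Mitsunobu ester of dihydroconiferyl alcohol 7 with silyl-protected ferulic acid 9.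
5. 7, 9 and 12 ⇐ Heck reactions of 4-iodoguaiacol 3 (or its silyl ether 4) with allyl alcohol, acrylic acid and acrolein; 3 ⇐ catechol.

Assumption: the sense of induction of the new step 9 cannot be predicted with certainty; the (R)-catalyst is written and its mirror image is used if the opposite sense is found.

Assumption: an intermediate that reacts on in the same flask without isolation is counted inside one step.

## Route

Step 1
Reactants: 1 catechol (benzene-1,2-diol)
Product: 2 guaiacol (2-methoxyphenol)
Conditions: Me2SO4 (1.0 equiv), NaOH (1.0 equiv), H2O, 40 °C; veratrole removed by base extraction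
Reagents that add atoms: dimethyl sulfate COS(=O)(=O)OC
Why: Williamson mono-O-methylation of the catechol mono-anion, the second hydroxyl being much less acidic once the first is ionised.

Step 2
Reactants: 2 guaiacol
Product: 3 4-iodo-2-methoxyphenol
Conditions: NIS (1.0 equiv), TsOH·H2O (10 mol%), MeCN, 0 to 25 °C
Reagents that add atoms: N-iodosuccinimide O=C1CCC(=O)N1I
Why: Electrophilic aromatic iodination directed para to the free hydroxyl, the strongest activating group.

Step 3
Reactants: 3 4-iodo-2-methoxyphenol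
Product: 4 (4-iodo-2-methoxyphenoxy)triisopropylsilane
Conditions: TIPSCl (1.1 equiv), imidazole (2 equiv), DMF, 25 °C
Reagents that add atoms: triisopropylsilyl chloride CC(C)[Si](Cl)(C(C)C)C(C)C
Why: Standard phenol silylation; the aryl silyl ether withstands the Heck, acid, trivalent-iodine and borohydride steps and is cleaved by fluoride at the end.

Step 4
Reactants: 3 4-iodo-2-methoxyphenol; 5 allyl alcohol (prop-2-en-1-ol)
Product: 7 dihydroconiferyl alcohol [4-(3-hydroxypropyl)-2-methoxyphenol], via 3-arylpropanal 6 (not isolated)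
Conditions: Pd(OAc)2 (2 mol%), Bu4NCl (1 equiv), NaHCO3 (2.5 equiv), DMF, 45 °C; then MeOH, NaBH4 (1.5 equiv), 0 °C
Reagents that add atoms: none
Why: Jeffery–Heck arylation of allyl alcohol, in which β-hydride elimination towards the carbinol gives the 3-arylpropanal, followed by borohydride reduction in the same flask.

Step 5
Reactants: 4 (4-iodo-2-methoxyphenoxy)triisopropylsilane; 8 acrylic acid
Product: 9 (E)-3-[3-methoxy-4-(triisopropylsilyloxy)phenyl]prop-2-enoic acid (O-silyl ferulic acid)
Conditions: Pd(OAc)2 (2 mol%), P(o-tol)3 (4 mol%), Et3N (3 equiv), MeCN, 80 °C; dilute citric acid work-up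
Reagents that add atoms: none
Why: Mizoroki–Heck arylation of acrylic acid, which gives the (E)-cinnamic acid through syn insertion and syn β-hydride elimination.

Step 6
Reactants: 7 dihydroconiferyl alcohol; 9 O-silyl ferulic acid
Product: 10 3-(4-hydroxy-3-methoxyphenyl)propyl (E)-3-[3-methoxy-4-(triisopropylsilyloxy)phenyl]prop-2-enoate
Conditions: PPh3 (1.2 equiv), DIAD (1.2 equiv), THF, 0 to 25 °C
Reagents that add atoms: none
Why: Mitsunobu esterification, in which the primary alcohol is activated and the carboxylic acid (pKa about 4.5) is the pronucleophile, so the phenol (pKa about 10) stays free.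

Step 7
Reactants: 4 (4-iodo-2-methoxyphenoxy)triisopropylsilane; 11 acrolein (prop-2-enal)
Product: 12 (E)-3-[3-methoxy-4-(triisopropylsilyloxy)phenyl]prop-2-enal (O-silyl coniferaldehyde)
Conditions: acrolein (2 equiv), Pd(OAc)2 (3 mol%), Bu4NCl (1 equiv), NaHCO3 (2.5 equiv), DMF, 40 °C
Reagents that add atoms: none
Why: Jeffery–Heck arylation of acrolein under mild phase-transfer conditions that spare the enal and the silyl ether, giving the (E)-cinnamaldehyde.

Step 8
Reactants: 10 phenol ester; 12 O-silyl coniferaldehyde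
Product: 13 racemic 3-[8-methoxy-2-phenyl-4-{(E)-2-[3-methoxy-4-(triisopropylsilyloxy)phenyl]ethenyl}-4H-1,3,2-benzodioxaborinin-6-yl]propyl (E)-3-[3-methoxy-4-(triisopropylsilyloxy)phenyl]prop-2-enoate
Conditions: PhB(OH)2 (1.1 equiv), EtCO2H (0.3 equiv), toluene, 80 °C, 4 Å molecular sieves; stopped before chromene formation sets in
Reagents that add atoms: phenylboronic acid OB(O)c1ccccc1
Why: Boron-templated ortho-specific hydroxyalkylation of a phenol by an aldehyde (Nagata-type benzodioxaborin formation); the aryl boronate delivers the enal carbonyl carbon to the only free ortho position in a 1,2-sense.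

Step 9
Reactants: 13 benzodioxaborin
Product: 14 3-[(2R)-8-methoxy-2-{3-methoxy-4-(triisopropylsilyloxy)phenyl}-2H-chromen-6-yl]propyl (E)-3-[3-methoxy-4-(triisopropylsilyloxy)phenyl]prop-2-enoate
Conditions: (R)-3,3'-bis(2,4,6-triisopropylphenyl)-1,1'-binaphthyl-2,2'-diyl N-triflylphosphoramide (5 mol%), toluene, 4 Å molecular sieves, −40 °C; Et3N quench
Reagents that add atoms: none
Why: Proposed new method: the strong chiral acid protonates the benzylic/allylic B–O–C oxygen of 13 and heterolyses the C4–O bond to a 1,3-diarylallyl cation held in a contact ion pair with the chiral phosphoramidate (which can also bind the pendant boron as an ate complex), so that the boron-bound aryloxide closes 6-endo onto the ring B terminus on one enantiotopic face, setting C2 as (R) while the racemic C4 centre of 13 is erased on ionisation and the released PhB(OH) unit collapses to boroxine and returns the acid; the closest known reactions are chiral N-triflylphosphoramide-catalysed intramolecular allylic substitutions of ortho-hydroxyaryl allylic alcohols to 2H-chromenes and the thermal, racemic benzodioxaborin-to-chromene conversion, but asymmetric acid-catalysed opening of a benzodioxaborin C–O bond has not been shown.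

Step 10
Reactants: 14 (R)-2H-chromene
Product: 15 3-[(2R,3R)-3-(dimethoxymethyl)-7-methoxy-2-{3-methoxy-4-(triisopropylsilyloxy)phenyl}-2,3-dihydro-1-benzofuran-5-yl]propyl (E)-3-[3-methoxy-4-(triisopropylsilyloxy)phenyl]prop-2-enoate
Conditions: PhI(OH)OTs (1.2 equiv, added in portions), MeOH/CH2Cl2 (3:1), 3 Å molecular sieves, −20 to 0 °C, dark
Reagents that add atoms: methanol CO
Why: Oxidative ring contraction by trivalent iodine: the electrophile adds to C3 anti to the 2-aryl group and methanol adds to C4, then the ring A carbon migrates from C4 to C3 with inversion as iodobenzene leaves (semipinacol-type 1,2-aryl shift) and the oxocarbenium ion is trapped by methanol, which sets C3 trans to the 2-aryl group.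

Step 11
Reactants: 15 dimethyl acetal
Product: 17 3-[(2R,3S)-3-(hydroxymethyl)-7-methoxy-2-{3-methoxy-4-(triisopropylsilyloxy)phenyl}-2,3-dihydro-1-benzofuran-5-yl]propyl (E)-3-[3-methoxy-4-(triisopropylsilyloxy)phenyl]prop-2-enoate, via 3-formyl dihydrobenzofuran 16 (not isolated)
Conditions: HCl (1 M aq., 0.2 equiv), THF/H2O, 25 °C; then MeOH, NaBH4 (3 equiv), 0 °C
Reagents that add atoms: water O
Why: Acid-catalysed acetal hydrolysis followed by chemoselective borohydride reduction of the aldehyde beside the cinnamate ester; the trans arrangement is the thermodynamic one at the epimerisable C3, and the change of descriptor from 3R to 3S is only a change of CIP priorities.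

Step 12
Reactants: 17 bis-silyl ether
Product: 18 target, 3-[(2R,3S)-3-(hydroxymethyl)-2-(4-hydroxy-3-methoxyphenyl)-7-methoxy-2,3-dihydro-1-benzofuran-5-yl]propyl (E)-3-(4-hydroxy-3-methoxyphenyl)prop-2-enoate
Conditions: Bu4NF (2.4 equiv), AcOH (2.6 equiv), THF, 0 °C
Reagents that add atoms: none
Why: Fluoride-induced cleavage of both aryl silyl ethers, buffered with acetic acid so that the cinnamate ester, the benzylic ether and both stereocentres are untouched.

## Compound list

1 | catechol | Oc1ccccc1O | starting material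
2 | guaiacol (2-methoxyphenol) | COc1ccccc1O | intermediate
3 | 4-iodo-2-methoxyphenol | COc1cc(I)ccc1O | intermediate
4 | (4-iodo-2-methoxyphenoxy)triisopropylsilane | COc1cc(I)ccc1O[Si](C(C)C)(C(C)C)C(C)C | intermediate
5 | allyl alcohol | C=CCO | starting material
6 | 3-(4-hydroxy-3-methoxyphenyl)propanal | COc1cc(CCC=O)ccc1O | intermediate
7 | 4-(3-hydroxypropyl)-2-methoxyphenol (dihydroconiferyl alcohol) | COc1cc(CCCO)ccc1O | intermediate
8 | acrylic acid | C=CC(=O)O | starting material
9 | (E)-3-[3-methoxy-4-(triisopropylsilyloxy)phenyl]prop-2-enoic acid | COc1cc(/C=C/C(=O)O)ccc1O[Si](C(C)C)(C(C)C)C(C)C | intermediate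
10 | 3-(4-hydroxy-3-methoxyphenyl)propyl (E)-3-[3-methoxy-4-(triisopropylsilyloxy)phenyl]prop-2-enoate | COc1cc(/C=C/C(=O)OCCCc2ccc(O)c(OC)c2)ccc1O[Si](C(C)C)(C(C)C)C(C)C | intermediate
11 | acrolein | C=CC=O | starting material
12 | (E)-3-[3-methoxy-4-(triisopropylsilyloxy)phenyl]prop-2-enal | COc1cc(/C=C/C=O)ccc1O[Si](C(C)C)(C(C)C)C(C)C | intermediate
13 | racemic 4-styryl-2-phenyl-4H-1,3,2-benzodioxaborinine carrying the 8-methoxy group and the 6-(3-acyloxypropyl) chain (full name in step 8) | COc1cc(/C=C/C(=O)OCCCc2cc(OC)c3OB(c4ccccc4)OC(/C=C/c4ccc(O[Si](C(C)C)(C(C)C)C(C)C)c(OC)c4)c3c2)ccc1O[Si](C(C)C)(C(C)C)C(C)C | intermediate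
14 | (2R)-2-aryl-8-methoxy-2H-chromene ester (full name in step 9) | COc1cc(/C=C/C(=O)OCCCc2cc(OC)c3c(c2)C=C[C@H](c2ccc(O[Si](C(C)C)(C(C)C)C(C)C)c(OC)c2)O3)ccc1O[Si](C(C)C)(C(C)C)C(C)C | intermediate
15 | (2R,3R)-trans-2-aryl-3-(dimethoxymethyl)-7-methoxy-2,3-dihydrobenzofuran ester (full name in step 10) | COc1cc(/C=C/C(=O)OCCCc2cc(OC)c3c(c2)[C@@H](C(OC)OC)[C@H](c2ccc(O[Si](C(C)C)(C(C)C)C(C)C)c(OC)c2)O3)ccc1O[Si](C(C)C)(C(C)C)C(C)C | intermediate
16 | (2R,3R)-trans-2-aryl-3-formyl-7-methoxy-2,3-dihydrobenzofuran ester | COc1cc(/C=C/C(=O)OCCCc2cc(OC)c3c(c2)[C@@H](C=O)[C@H](c2ccc(O[Si](C(C)C)(C(C)C)C(C)C)c(OC)c2)O3)ccc1O[Si](C(C)C)(C(C)C)C(C)C | intermediate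
17 | (2R,3S)-trans-2-aryl-3-(hydroxymethyl)-7-methoxy-2,3-dihydrobenzofuran ester, both phenols as triisopropylsilyl ethers (full name in step 11) | COc1cc(/C=C/C(=O)OCCCc2cc(OC)c3c(c2)[C@@H](CO)[C@H](c2ccc(O[Si](C(C)C)(C(C)C)C(C)C)c(OC)c2)O3)ccc1O[Si](C(C)C)(C(C)C)C(C)C | intermediate
18 | 3-[(2R,3S)-3-(hydroxymethyl)-2-(4-hydroxy-3-methoxyphenyl)-7-methoxy-2,3-dihydro-1-benzofuran-5-yl]propyl (E)-3-(4-hydroxy-3-methoxyphenyl)prop-2-enoate | COc1cc(/C=C/C(=O)OCCCc2cc(OC)c3c(c2)[C@@H](CO)[C@H](c2ccc(O)c(OC)c2)O3)ccc1O | target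

## Step count and risks

Total step count: 12. Longest linear sequence: 10 (steps 1, 2, 3, 5, 6, 8, 9, 10, 11, 12).

Three steps most likely to fail:

Step 9 (the proposed new step). The risks are low enantioselectivity, because a free ortho-quinone methide can close without the catalyst, and re-ionisation of the product by the strong acid. The fallback uses known chemistry and sets out from 13. Heating 13 in toluene with acetic acid at reflux effects the established thermal loss of the boron unit and ring closure to the racemic 2-aryl-8-methoxy-2H-chromene ester F1. Preparative chiral supercritical-fluid chromatography on a cellulose tris(3,5-dimethylphenylcarbamate) phase removes the (S)-2-aryl-8-methoxy-2H-chromene ester F2, and the (R)-enantiomer collected is 14, where the route is rejoined.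

Step 8. The condensation may be slow with the conjugated enal, or may run on to racemic chromene instead of stopping at the dioxaborin. The fallback sets out from 10 (with 12) and changes the template from boron to magnesium. Phenol 10 is converted into its bromomagnesium phenoxide (EtMgBr, 1.0 equiv, toluene/CH2Cl2, 0 °C), which adds ortho-specifically and 1,2 to 12 to give the racemic allylic benzylic diol 3-{4-hydroxy-3-[(E)-1-hydroxy-3-aryl-prop-2-enyl]-5-methoxyphenyl}propyl ester F3. Condensation of F3 with PhB(OH)2 (MgSO4, CH2Cl2, 25 °C) then gives 13, where the route is rejoined.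

Step 10. The trivalent-iodine reagent may instead abstract hydride from C2 to give a flavylium ion, and the sulfonic acid formed may open the acid-labile chromene before it contracts. The fallback sets out from 14 and separates addition from rearrangement. NBS in MeOH/CH2Cl2 at −20 °C gives, by anti bromo-methoxylation, the (2S,3R,4S)-3-bromo-4-methoxychroman ester F4 (bromine anti to the 2-aryl group, methoxy anti to bromine). AgBF4 in MeOH then removes bromide with the same anti 1,2-shift of the ring A carbon and methanol capture, giving acetal 15, where the route is rejoined.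

Further compounds
F1 | step 9 | racemic 3-[8-methoxy-2-{3-methoxy-4-(triisopropylsilyloxy)phenyl}-2H-chromen-6-yl]propyl (E)-3-[3-methoxy-4-(triisopropylsilyloxy)phenyl]prop-2-enoate | COc1cc(/C=C/C(=O)OCCCc2cc(OC)c3c(c2)C=CC(c2ccc(O[Si](C(C)C)(C(C)C)C(C)C)c(OC)c2)O3)ccc1O[Si](C(C)C)(C(C)C)C(C)C
F2 | step 9 | (2S)-enantiomer of 14 | COc1cc(/C=C/C(=O)OCCCc2cc(OC)c3c(c2)C=C[C@@H](c2ccc(O[Si](C(C)C)(C(C)C)C(C)C)c(OC)c2)O3)ccc1O[Si](C(C)C)(C(C)C)C(C)C
F3 | step 8 | racemic 3-{4-hydroxy-3-[(E)-1-hydroxy-3-{3-methoxy-4-(triisopropylsilyloxy)phenyl}prop-2-enyl]-5-methoxyphenyl}propyl (E)-3-[3-methoxy-4-(triisopropylsilyloxy)phenyl]prop-2-enoate | COc1cc(/C=C/C(=O)OCCCc2cc(OC)c(O)c(c2)C(O)/C=C/c2ccc(O[Si](C(C)C)(C(C)C)C(C)C)c(OC)c2)ccc1O[Si](C(C)C)(C(C)C)C(C)C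
F4 | step 10 | 3-[(2S,3R,4S)-3-bromo-4,8-dimethoxy-2-{3-methoxy-4-(triisopropylsilyloxy)phenyl}-3,4-dihydro-2H-chromen-6-yl]propyl (E)-3-[3-methoxy-4-(triisopropylsilyloxy)phenyl]prop-2-enoate | COc1cc(/C=C/C(=O)OCCCc2cc(OC)c3c(c2)[C@H](OC)[C@@H](Br)[C@H](c2ccc(O[Si](C(C)C)(C(C)C)C(C)C)c(OC)c2)O3)ccc1O[Si](C(C)C)(C(C)C)C(C)C
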